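A direct plan would acylate both primary amines of spermine A1 with succinimidyl dihydrocaffeate A2 to give N1,N14-bis(dihydrocaffeoyl)spermine A3, would move one acyl group from N14 to N10 while trapping the freed amine as N14-salicylidene kukoamine B A4, and would cleave the imine with aqueous acid. Its weakest steps would be:
- the N14→N10 acyl shift in A3, which would run uphill from a secondary to a tertiary amide;
- its restriction to one of two identical chain ends, which a single proton would have to secure;
- the long heating of free catechols on the way to A4, which invites oxidation and O-acylation.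

The proposed route would never handle spermine. It reads the N5–C6–C7–C8–C9–N10 bridge as a saturated but-2-yne-1,4-diamine and cuts it at C6–N5 and C6–C7. In one copper-catalysed alkyne Mannich reaction, formaldehyde (C6) would join an N1-acylated, N5-benzylated 1,3-diaminopropane to an N10-acylated N-propargyl-N-(2-cyanoethyl) amide, whose nitrile is the latent C13–N14 end. Each acyl group is put on a fragment in which only one nitrogen can take it, so no acyl shift and no choice between two chain ends arises. The catechols stay benzylated until one final hydrogenation, which also saturates the chain, reduces the nitrile and frees N5.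

Key step: step 5

Remark: spermine numbering is used for the chain (N1, C2–C4, N5, C6–C9, N10, C11–C13, N14). The target is written as the free base; it would come out of the acidic last step as its N5,N14 bis(acetate), the same compound in protonated form, and the free base would be set free by neutralisation at 0 °C directly before use. Compounds 1, 2, 4, 7, 8 and 12 are taken as commercial.

Step 1
Reactants: 1 3,4-bis(benzyloxy)benzaldehyde; 2 malonic acid
Product: 3 (E)-3-[3,4-bis(benzyloxy)phenyl]prop-2-enoic acid (di-O-benzylcaffeic acid)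
Conditions: 2 (1.5 equiv), pyridine, piperidine (0.1 equiv), 100 °C; cold aq HCl, filter, recrystallise (EtOH)
Reagents that add atoms: none
Why: In this Knoevenagel–Doebner condensation the adduct of malonic acid and the aldehyde loses water and CO2 in a decarboxylative elimination that gives only the (E)-cinnamic acid, whose alkene costs nothing because the last step saturates it.

Step 2
Reactants: 3 di-O-benzylcaffeic acid; 4 N-benzylpropane-1,3-diamine
Product: 6 (E)-N-[3-(benzylamino)propyl]-3-[3,4-bis(benzyloxy)phenyl]prop-2-enamide, via N-acylimidazole 5 (not isolated)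
Conditions: CDI (1,1'-carbonyldiimidazole, 1.05 equiv), THF, rt, 1 h; then added to 4 (1.3 equiv), THF, −20 °C to rt; aqueous wash, chromatography
Reagents that add atoms: none
Why: In this amide coupling through an N-acylimidazole the mild acyl donor 5 should react with the unhindered primary amine of 4 much faster than with its N-benzyl secondary amine at low temperature, which fixes the acyl group on N1 and leaves N5 as a secondary amine for the key step.

Step 3
Reactants: 7 propargylamine (prop-2-yn-1-amine); 8 acrylonitrile
Product: 9 3-(prop-2-yn-1-ylamino)propanenitrile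
Conditions: 7 (1.5 equiv), 8 (1.0 equiv), MeOH, 0 °C to rt; evaporate, bulb-to-bulb distillation
Reagents that add atoms: none
Why: In this aza-Michael addition (cyanoethylation) the primary amine should add once at room temperature, the second addition being slower for the more hindered adduct and further held back by the excess of volatile 7, and the nitrile arm supplies C11–C13 and N14.

Step 4
Reactants: 3 di-O-benzylcaffeic acid; 9 3-(prop-2-yn-1-ylamino)propanenitrile
Product: 11 (E)-3-[3,4-bis(benzyloxy)phenyl]-N-(2-cyanoethyl)-N-(prop-2-yn-1-yl)prop-2-enamide, via acid chloride 10 (not isolated)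
Conditions: (COCl)2 (1.2 equiv), DMF (cat.), CH2Cl2, 0 °C to rt, concentrate; then 9 (1.1 equiv), Et3N (1.5 equiv), CH2Cl2, 0 °C to rt
Reagents that add atoms: none
Why: In this acylation of a secondary amine with an acid chloride, 9 has a single N–H, so the second acyl group can only end on the future N10, and the alkyne and the nitrile are inert.

Step 5
Reactants: 6 (E)-N-[3-(benzylamino)propyl]-3-[3,4-bis(benzyloxy)phenyl]prop-2-enamide; 11 (E)-3-[3,4-bis(benzyloxy)phenyl]-N-(2-cyanoethyl)-N-(prop-2-yn-1-yl)prop-2-enamide; 12 formaldehyde (used as paraformaldehyde)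
Product: 14 (E)-N-[4-(benzyl{3-[(E)-3-(3,4-bis(benzyloxy)phenyl)prop-2-enamido]propyl}amino)but-2-yn-1-yl]-3-[3,4-bis(benzyloxy)phenyl]-N-(2-cyanoethyl)prop-2-enamide (fully masked 7,8-didehydro kukoamine B), via N-hydroxymethyl amine 13 (not isolated)
Conditions: 6 (1.0 equiv), 11 (1.1 equiv), 12 (1.5 equiv CH2O), CuBr (10 mol%), degassed 1,4-dioxane, 80 °C, Ar; aq NH3/NH4Cl wash, chromatography
Reagents that add atoms: none
Why: Amine 6 and formaldehyde should condense through carbinolamine 13 to an N-methyleneiminium ion, CuBr should turn the terminal C–H of 11 into a copper acetylide, and addition of the acetylide to the iminium carbon forms C6–C7 next to the new C6–N5 bond. This is the alkyne Mannich reaction (aldehyde–alkyne–amine coupling), and its closest use is the copper-catalysed aminomethylation of N-propargyl amides and lactams with paraformaldehyde and secondary amines to 4-aminobut-2-ynyl amides. No ring is closed and no stereocenter is formed. The step needs exactly one alkynylmethyl group on N5 and none elsewhere, which the substrate secures because N5 is the only amine present (N1 and N10 are amides, N14 is a nitrile) and its benzyl group leaves it one N–H. Closure of the iminium ion onto the N1–H amide to an N-acyl hexahydropyrimidine is reversible, as is aminal formation, and should be drained by the irreversible C–C bond formation; the tertiary amide of 11 cannot cyclise onto its alkyne, and exclusion of air suppresses oxidative alkyne dimerisation. In one operation the step assembles all fourteen chain atoms with both acyl groups already on N1 and N10.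

Step 6
Reactants: 14 fully masked 7,8-didehydro kukoamine B
Product: 15 kukoamine B
Conditions: H2 (4 bar), Pd(OH)2/C (20 wt% Pd), MeOH–AcOH (4:1), rt; filter under Ar; C18 chromatography (H2O–MeCN), lyophilise
Reagents that add atoms: none
Why: In this catalytic hydrogenation with hydrogenolysis, Pd(OH)2/C should saturate the alkyne and both cinnamoyl alkenes, reduce the nitrile to the primary amine and cleave the four O-benzyl groups and the N-benzyl group (eleven equivalents of H2), while acetic acid keeps N5 and N14 protonated, which suppresses coupling of the imine intermediate with amines and any N10→N14 acyl shift.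

## Compound list
1 | 3,4-bis(benzyloxy)benzaldehyde | O=Cc1ccc(OCc2ccccc2)c(OCc2ccccc2)c1 | starting material
2 | malonic acid | OC(=O)CC(=O)O | starting material
3 | (E)-3-[3,4-bis(benzyloxy)phenyl]prop-2-enoic acid (di-O-benzylcaffeic acid) | OC(=O)/C=C/c1ccc(OCc2ccccc2)c(OCc2ccccc2)c1 | intermediate
4 | N-benzylpropane-1,3-diamine | NCCCNCc1ccccc1 | starting material
5 | (E)-3-[3,4-bis(benzyloxy)phenyl]-1-(1H-imidazol-1-yl)prop-2-en-1-one (N-acylimidazole of 3) | O=C(/C=C/c1ccc(OCc2ccccc2)c(OCc2ccccc2)c1)n1ccnc1 | intermediate
6 | (E)-N-[3-(benzylamino)propyl]-3-[3,4-bis(benzyloxy)phenyl]prop-2-enamide | O=C(/C=C/c1ccc(OCc2ccccc2)c(OCc2ccccc2)c1)NCCCNCc1ccccc1 | intermediate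
7 | propargylamine (prop-2-yn-1-amine) | C#CCN | starting material
8 | acrylonitrile | C=CC#N | starting material
9 | 3-(prop-2-yn-1-ylamino)propanenitrile | C#CCNCCC#N | intermediate
10 | (E)-3-[3,4-bis(benzyloxy)phenyl]prop-2-enoyl chloride | O=C(Cl)/C=C/c1ccc(OCc2ccccc2)c(OCc2ccccc2)c1 | intermediate
11 | (E)-3-[3,4-bis(benzyloxy)phenyl]-N-(2-cyanoethyl)-N-(prop-2-yn-1-yl)prop-2-enamide | C#CCN(CCC#N)C(=O)/C=C/c1ccc(OCc2ccccc2)c(OCc2ccccc2)c1 | intermediate
12 | formaldehyde (as paraformaldehyde) | C=O | starting material
13 | (E)-N-{3-[benzyl(hydroxymethyl)amino]propyl}-3-[3,4-bis(benzyloxy)phenyl]prop-2-enamide (carbinolamine of 6) | OCN(Cc1ccccc1)CCCNC(=O)/C=C/c1ccc(OCc2ccccc2)c(OCc2ccccc2)c1 | intermediate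
14 | (E)-N-[4-(benzyl{3-[(E)-3-(3,4-bis(benzyloxy)phenyl)prop-2-enamido]propyl}amino)but-2-yn-1-yl]-3-[3,4-bis(benzyloxy)phenyl]-N-(2-cyanoethyl)prop-2-enamide | N#CCCN(CC#CCN(Cc1ccccc1)CCCNC(=O)/C=C/c1ccc(OCc2ccccc2)c(OCc2ccccc2)c1)C(=O)/C=C/c1ccc(OCc2ccccc2)c(OCc2ccccc2)c1 | intermediate
15 | kukoamine B (N1,N10-bis(dihydrocaffeoyl)spermine), achiral | NCCCN(CCCCNCCCNC(=O)CCc1ccc(O)c(O)c1)C(=O)CCc1ccc(O)c(O)c1 | target

Total step count: 6. Longest linear sequence: 4 steps (1 → 2 → 5 → 6; the branches through step 4 are equally long).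

Steps most likely to fail:

Risk 1, the three-component coupling (step 5). The iminium ion may be held back as a cyclic N-acyl aminal or as formaldehyde-derived aminals that do not reopen fast enough, or the copper acetylide may dimerise, so that conversion stalls. The fallback forms the C6–N5 bond by reductive amination of a saturated aldehyde; it sets out from acid chloride 10 and comes back to the route at 15. Commercial 4,4-diethoxybutan-1-amine would be cyanoethylated with 8 (MeOH, rt) to 3-[(4,4-diethoxybutyl)amino]propanenitrile F1, and acylation with 10 (Et3N, CH2Cl2) would then give (E)-3-[3,4-bis(benzyloxy)phenyl]-N-(2-cyanoethyl)-N-(4,4-diethoxybutyl)prop-2-enamide F2. Cleavage of the acetal (1 M aq HCl, THF, rt) would give (E)-3-[3,4-bis(benzyloxy)phenyl]-N-(2-cyanoethyl)-N-(4-oxobutyl)prop-2-enamide F3. This aldehyde would be joined to amine 6 with NaBH(OAc)3 in 1,2-dichloroethane to the 7,8-saturated analogue of 14, (E)-N-[4-(benzyl{3-[(E)-3-(3,4-bis(benzyloxy)phenyl)prop-2-enamido]propyl}amino)butyl]-3-[3,4-bis(benzyloxy)phenyl]-N-(2-cyanoethyl)prop-2-enamide F4. Hydrogenation under the conditions of step 6 would then give 15. This path also removes any risk of chain cleavage at the allylic stage of the alkyne reduction.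

Risk 2, the global hydrogenation (step 6). The nitrile is the slowest function to reduce; its imine intermediate may couple with an amine of a second molecule, or the reduction may stop at partly reduced material while the benzyl groups are already gone. The fallback replaces nitrile reduction by carbamate hydrogenolysis; it sets out from acid chloride 10 and comes back at 15. Commercial benzyl N-(3-aminopropyl)carbamate (3 equiv) would be mono-alkylated with propargyl bromide (K2CO3, MeCN, 0 °C) to benzyl N-[3-(prop-2-yn-1-ylamino)propyl]carbamate F5. Acylation with 10 (Et3N, CH2Cl2) would give benzyl N-[3-({(E)-3-[3,4-bis(benzyloxy)phenyl]prop-2-enoyl}(prop-2-yn-1-yl)amino)propyl]carbamate F6. Coupling of this alkyne with 6 and 12 under the conditions of step 5 would give the N14-benzyloxycarbonyl analogue of 14, benzyl N-{3-[{4-(benzyl{3-[(E)-3-(3,4-bis(benzyloxy)phenyl)prop-2-enamido]propyl}amino)but-2-yn-1-yl}{(E)-3-[3,4-bis(benzyloxy)phenyl]prop-2-enoyl}amino]propyl}carbamate F7. Hydrogenation with H2 and Pd/C in MeOH–AcOH, where only C–C saturation and benzyl-type hydrogenolysis are asked of the catalyst, would then give 15.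

Risk 3, the selective N1 acylation (step 2). The N-benzyl secondary amine may be acylated as well, or the imidazolide may react so slowly that warming erodes the primary/secondary selectivity. The fallback acylates a symmetric diamine and introduces the benzyl group afterwards; it sets out from N-acylimidazole 5 and comes back at 6. Addition of 5 to a large excess of 1,3-diaminopropane (5 equiv, THF, 0 °C) would give (E)-N-(3-aminopropyl)-3-[3,4-bis(benzyloxy)phenyl]prop-2-enamide F8. Condensation with benzaldehyde (MeOH, rt) would give (E)-N-{3-[(E)-benzylideneamino]propyl}-3-[3,4-bis(benzyloxy)phenyl]prop-2-enamide F9, and reduction of this imine in the same flask with NaBH4 at 0 °C would give 6.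

Further compounds
F1 | step 5 | 3-[(4,4-diethoxybutyl)amino]propanenitrile | CCOC(CCCNCCC#N)OCC
F2 | step 5 | (E)-3-[3,4-bis(benzyloxy)phenyl]-N-(2-cyanoethyl)-N-(4,4-diethoxybutyl)prop-2-enamide | CCOC(CCCN(CCC#N)C(=O)/C=C/c1ccc(OCc2ccccc2)c(OCc2ccccc2)c1)OCC
F3 | step 5 | (E)-3-[3,4-bis(benzyloxy)phenyl]-N-(2-cyanoethyl)-N-(4-oxobutyl)prop-2-enamide | O=CCCCN(CCC#N)C(=O)/C=C/c1ccc(OCc2ccccc2)c(OCc2ccccc2)c1
F4 | step 5 | (E)-N-[4-(benzyl{3-[(E)-3-(3,4-bis(benzyloxy)phenyl)prop-2-enamido]propyl}amino)butyl]-3-[3,4-bis(benzyloxy)phenyl]-N-(2-cyanoethyl)prop-2-enamide | N#CCCN(CCCCN(Cc1ccccc1)CCCNC(=O)/C=C/c1ccc(OCc2ccccc2)c(OCc2ccccc2)c1)C(=O)/C=C/c1ccc(OCc2ccccc2)c(OCc2ccccc2)c1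
F5 | step 6 | benzyl N-[3-(prop-2-yn-1-ylamino)propyl]carbamate | C#CCNCCCNC(=O)OCc1ccccc1
F6 | step 6 | benzyl N-[3-({(E)-3-[3,4-bis(benzyloxy)phenyl]prop-2-enoyl}(prop-2-yn-1-yl)amino)propyl]carbamate | C#CCN(CCCNC(=O)OCc1ccccc1)C(=O)/C=C/c1ccc(OCc2ccccc2)c(OCc2ccccc2)c1
F7 | step 6 | benzyl N-{3-[{4-(benzyl{3-[(E)-3-(3,4-bis(benzyloxy)phenyl)prop-2-enamido]propyl}amino)but-2-yn-1-yl}{(E)-3-[3,4-bis(benzyloxy)phenyl]prop-2-enoyl}amino]propyl}carbamate | O=C(OCc1ccccc1)NCCCN(CC#CCN(Cc1ccccc1)CCCNC(=O)/C=C/c1ccc(OCc2ccccc2)c(OCc2ccccc2)c1)C(=O)/C=C/c1ccc(OCc2ccccc2)c(OCc2ccccc2)c1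
F8 | step 2 | (E)-N-(3-aminopropyl)-3-[3,4-bis(benzyloxy)phenyl]prop-2-enamide | NCCCNC(=O)/C=C/c1ccc(OCc2ccccc2)c(OCc2ccccc2)c1
F9 | step 2 | (E)-N-{3-[(E)-benzylideneamino]propyl}-3-[3,4-bis(benzyloxy)phenyl]prop-2-enamide | O=C(/C=C/c1ccc(OCc2ccccc2)c(OCc2ccccc2)c1)NCCC/N=C/c1ccccc1
A1 | direct plan | spermine (N,N'-bis(3-aminopropyl)butane-1,4-diamine) | NCCCNCCCCNCCCN
A2 | direct plan | 2,5-dioxopyrrolidin-1-yl 3-(3,4-dihydroxyphenyl)propanoate (succinimidyl dihydrocaffeate) | O=C(CCc1ccc(O)c(O)c1)ON1C(=O)CCC1=O
A3 | direct plan | N1,N14-bis(dihydrocaffeoyl)spermine (kukoamine A) | O=C(CCc1ccc(O)c(O)c1)NCCCNCCCCNCCCNC(=O)CCc1ccc(O)c(O)c1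
A4 | direct plan | N14-salicylidene kukoamine B, (E)-imine | Oc1ccccc1/C=N/CCCN(CCCCNCCCNC(=O)CCc1ccc(O)c(O)c1)C(=O)CCc1ccc(O)c(O)c1
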